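**Plan**
1. Retrosynthesis: the C6 O–Si bond and both benzoate C–O bonds are cut last, leading back to a silylated dienoate. The ring is then opened at C4–C5 and C1–C6, with CO2 put back as a lactone bridge, giving a 3-carbomethoxy-2-pyrone and an E-enediol derivative. That alkene is cut at its vinyl C–O(benzoyl) and C–B bonds back to a silyl ynol ether.
2. Enabling feature: the ring diene C1=C2–C3=C4 with an acyl-level carbon on C1 is C3–C6 of a 3-carboxy-2-pyrone after loss of CO2, and C5/C6 are the two carbons of an E-1,2-dioxygenated alkene.
3. Forward: the two-carbon dienophile is made first (ynolate O-silylation, C-desilylation, hydroboration, copper-mediated benzoate coupling). The only ring, the six-membered carbocycle, then forms in one [4+2]/retro-[4+2] operation. Ester reduction, benzoylation and desilylation finish the route.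
4. Stereochemistry: the trans C5/C6 relationship is the E geometry of the dienophile (fixed by syn-hydroboration) carried over suprafacially. The absolute configuration comes from the chiral Cu(OTf)2–bis(oxazoline) catalyst.

Key step: step 5

Remark on the chemistry: the (S,S)-tert-butyl-bis(oxazoline) ligand is assumed to give the (5R,6R) series through a siloxy-endo approach; if the sense proves opposite, the (R,R)-ligand is used with no other change.

**Step 1**
Reactants: 1 ethynyltrimethylsilane
Product: 4 triisopropyl{[(trimethylsilyl)ethynyl]oxy}silane, via lithium (trimethylsilyl)acetylide 2 (not isolated), via lithium 2-(trimethylsilyl)ethynolate 3 (not isolated)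
Conditions: n-BuLi, THF, −78 °C; LiOOt-Bu (from t-BuOOH and LiN(SiMe3)2, THF, −78 °C), −78 → 0 °C; TIPSOTf, −78 → 0 °C
Reagents that add atoms: tert-butyl hydroperoxide (used as its lithium salt), CC(C)(C)OO; triisopropylsilyl trifluoromethanesulfonate, CC(C)[Si](OS(=O)(=O)C(F)(F)F)(C(C)C)C(C)C
Why: The acetylide should attack the O–O bond of lithium tert-butyl peroxide (electrophilic oxygen transfer to an organolithium) to give the ynolate, which the bulky silyl triflate should silylate on oxygen rather than carbon (ynolate O-silylation).

**Step 2**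
Reactants: 4 triisopropyl{[(trimethylsilyl)ethynyl]oxy}silane
Product: 5 (ethynyloxy)triisopropylsilane
Conditions: K2CO3 (0.2 equiv), MeOH, 0 °C, short contact; pentane work-up, careful concentration
Reagents that add atoms: none
Why: Base-catalysed methanolysis of the C(sp)–SiMe3 bond (protodesilylation) should be fast at the unhindered trimethylsilyl group, while the branched triisopropylsilyl group on oxygen is shielded from methoxide.

**Step 3**
Reactants: 5 (ethynyloxy)triisopropylsilane
Product: 6 triisopropyl{[(E)-2-(4,4,5,5-tetramethyl-1,3,2-dioxaborolan-2-yl)ethenyl]oxy}silane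
Conditions: pinacolborane (1.1 equiv), Cp2Zr(H)Cl (5 mol%), Et3N (10 mol%), CH2Cl2, rt
Reagents that add atoms: pinacolborane, B1OC(C)(C)C(C)(C)O1
Why: Zirconocene-hydride-catalysed syn-hydroboration of a terminal alkyne should place boron on the terminal carbon β to oxygen, as with alkoxyacetylenes, and syn delivery of H and B fixes the E geometry.

**Step 4**
Reactants: 6 triisopropyl{[(E)-2-(4,4,5,5-tetramethyl-1,3,2-dioxaborolan-2-yl)ethenyl]oxy}silane; 7 benzoic acid
Product: 8 (E)-2-[(triisopropylsilyl)oxy]ethenyl benzoate
Conditions: Cu(OAc)2 (2.2 equiv), Et3N (3 equiv), 4 Å MS, CH2Cl2, rt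
Reagents that add atoms: none
Why: In this Chan–Lam–Evans coupling the alkenyl group should pass from boron to copper benzoate, and C–O reductive elimination from the trivalent copper intermediate should occur with retention of the E geometry.

**Step 5**
Reactants: 8 (E)-2-[(triisopropylsilyl)oxy]ethenyl benzoate; 9 methyl 2-oxo-2H-pyran-3-carboxylate
Product: 11 methyl (5R,6R)-5-(benzoyloxy)-6-[(triisopropylsilyl)oxy]cyclohexa-1,3-diene-1-carboxylate, via bridged bicyclic lactone 10 (not isolated)
Conditions: Cu(OTf)2 (10 mol%), (S,S)-t-Bu-bis(oxazoline) (11 mol%), 4 Å MS, CH2Cl2, −40 → 0 °C; filtration through silica; PhMe, 80 °C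
Reagents that add atoms: none
Why: Divalent copper chelates the lactone and ester carbonyls of 9 and lowers the diene LUMO, so that 8 should add in an asynchronous inverse-electron-demand Diels–Alder reaction in which the benzoate-bearing carbon (β to the stronger silyloxy donor) bonds first to pyrone C6 and the silyloxy carbon then bonds to C3; warming then triggers retro-[4+2] loss of CO2 from lactone 10. The closest known reaction type is the chiral Cu(OTf)2–bis(oxazoline)-catalysed cycloaddition of 3-carboalkoxy-2-pyrones with enol ethers, followed by thermal decarboxylation of the bridged lactone. The six-membered carbocycle is closed by intermolecular [4+2] cycloaddition, which forms both ring bonds (C4–C5 and C1–C6 in target numbering) in one suprafacial event, and the lactone bridge is then excised as CO2 to leave the monocyclic diene. The trans C5/C6 relationship is controlled by the E geometry of 8, and the absolute configuration by the tert-butyl groups of the ligand, which block one face of the square-planar chelate, together with the siloxy-endo orientation. The step needs one regiochemistry, one pyrone face and one endo/exo mode (the bridgeheads are erased on decarboxylation, so an error in either of the last two gives the enantiomer), and it must stop at the diene; the donor gap between silyloxy and benzoyloxy, the rigid two-point chelate, the bulky silyl group that disfavours silyl transfer and a stepwise Mukaiyama–Michael path, and copper-free neutral heating at 80 °C are expected to secure this.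

**Step 6**
Reactants: 11 methyl (5R,6R)-5-(benzoyloxy)-6-[(triisopropylsilyl)oxy]cyclohexa-1,3-diene-1-carboxylate
Product: 12 (1R,6R)-5-(hydroxymethyl)-6-[(triisopropylsilyl)oxy]cyclohexa-2,4-dien-1-ol
Conditions: i-Bu2AlH (5 equiv), CH2Cl2, −78 °C; aq. Rochelle salt
Reagents that add atoms: none
Why: i-Bu2AlH should effect 1,2-reduction of the dienoate to the allylic alcohol and reductive cleavage of the benzoate in the same operation, at a temperature where the stereocentres, the diene and the silyl ether are untouched.

**Step 7**
Reactants: 12 (1R,6R)-5-(hydroxymethyl)-6-[(triisopropylsilyl)oxy]cyclohexa-2,4-dien-1-ol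
Product: 13 {(5R,6R)-5-(benzoyloxy)-6-[(triisopropylsilyl)oxy]cyclohexa-1,3-dien-1-yl}methyl benzoate
Conditions: BzCl (2.5 equiv), pyridine, DMAP (cat.), CH2Cl2, 0 °C → rt
Reagents that add atoms: benzoyl chloride, O=C(Cl)c1ccccc1
Why: DMAP-catalysed acylation (nucleophilic catalysis through the N-benzoylpyridinium ion) should esterify both the primary and the secondary allylic hydroxyl, and the mild base should not provoke elimination to an arene.

**Step 8**
Reactants: 13 {(5R,6R)-5-(benzoyloxy)-6-[(triisopropylsilyl)oxy]cyclohexa-1,3-dien-1-yl}methyl benzoate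
Product: 14 [(5R,6R)-5-(benzoyloxy)-6-hydroxycyclohexa-1,3-dien-1-yl]methyl benzoate
Conditions: HF·pyridine, pyridine, THF, 0 °C → rt
Reagents that add atoms: none
Why: Fluoride-mediated Si–O cleavage under buffered, weakly acidic conditions (HF·pyridine desilylation) should free the C6 hydroxyl without the 1,2-benzoyl migration that a basic fluoride source could cause.

**Compound list**
1 | ethynyltrimethylsilane | C#C[Si](C)(C)C | starting material
2 | lithium (trimethylsilyl)acetylide | [Li]C#C[Si](C)(C)C | intermediate
3 | lithium 2-(trimethylsilyl)ethynolate | [Li+].[O-]C#C[Si](C)(C)C | intermediate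
4 | triisopropyl{[(trimethylsilyl)ethynyl]oxy}silane | C[Si](C)(C)C#CO[Si](C(C)C)(C(C)C)C(C)C | intermediate
5 | (ethynyloxy)triisopropylsilane | C#CO[Si](C(C)C)(C(C)C)C(C)C | intermediate
6 | triisopropyl{[(E)-2-(4,4,5,5-tetramethyl-1,3,2-dioxaborolan-2-yl)ethenyl]oxy}silane | CC(C)[Si](O/C=C/B1OC(C)(C)C(C)(C)O1)(C(C)C)C(C)C | intermediate
7 | benzoic acid | OC(=O)c1ccccc1 | starting material
8 | (E)-2-[(triisopropylsilyl)oxy]ethenyl benzoate | O=C(O/C=C/O[Si](C(C)C)(C(C)C)C(C)C)c1ccccc1 | intermediate
9 | methyl 2-oxo-2H-pyran-3-carboxylate | COC(=O)C1=CC=COC1=O | starting material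
10 | methyl (1R,4S,7R,8R)-7-(benzoyloxy)-3-oxo-8-[(triisopropylsilyl)oxy]-2-oxabicyclo[2.2.2]oct-5-ene-4-carboxylate (silyloxy group syn to the C5=C6 bridge, benzoyloxy group syn to the lactone bridge) | COC(=O)[C@@]12C=C[C@@H](OC1=O)[C@@H](OC(=O)c3ccccc3)[C@@H]2O[Si](C(C)C)(C(C)C)C(C)C | intermediate
11 | methyl (5R,6R)-5-(benzoyloxy)-6-[(triisopropylsilyl)oxy]cyclohexa-1,3-diene-1-carboxylate | COC(=O)C1=CC=C[C@@H](OC(=O)c2ccccc2)[C@@H]1O[Si](C(C)C)(C(C)C)C(C)C | intermediate
12 | (1R,6R)-5-(hydroxymethyl)-6-[(triisopropylsilyl)oxy]cyclohexa-2,4-dien-1-ol | OCC1=CC=C[C@@H](O)[C@@H]1O[Si](C(C)C)(C(C)C)C(C)C | intermediate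
13 | {(5R,6R)-5-(benzoyloxy)-6-[(triisopropylsilyl)oxy]cyclohexa-1,3-dien-1-yl}methyl benzoate | O=C(OCC1=CC=C[C@@H](OC(=O)c2ccccc2)[C@@H]1O[Si](C(C)C)(C(C)C)C(C)C)c1ccccc1 | intermediate
14 | [(5R,6R)-5-(benzoyloxy)-6-hydroxycyclohexa-1,3-dien-1-yl]methyl benzoate | O=C(OCC1=CC=C[C@@H](OC(=O)c2ccccc2)[C@@H]1O)c1ccccc1 | target

**Step count**
Total steps: 8. Longest linear sequence: 8 steps (1 → 14).

**Steps most likely to fail**

Step 5. Incomplete discrimination between the two pyrone faces, or between the siloxy-endo and siloxy-exo approach, would erode the enantiomeric purity, since either error leads to the mirror-image diene once the bridgeheads are lost. A stepwise addition with bond rotation could also loosen the trans relationship. The fallback moves stereocontrol from the catalyst to a covalently bound chiral acyl group that the route cleaves anyway. It sets out from boronate 6 and comes back at diol 12. Copper-mediated coupling of 6 with (S)-2-methoxy-2-phenylacetic acid in place of 7 would give (E)-2-[(triisopropylsilyl)oxy]ethenyl (2S)-2-methoxy-2-phenylacetate F1. Cycloaddition with 9 under an achiral Lewis acid (Zn(OTf)2, CH2Cl2) would pass through the unisolated bridged lactone, shown for the isomer that corresponds to 10, methyl (1R,4S,7R,8R)-7-{[(2S)-2-methoxy-2-phenylacetyl]oxy}-3-oxo-8-[(triisopropylsilyl)oxy]-2-oxabicyclo[2.2.2]oct-5-ene-4-carboxylate F2. Decarboxylation in PhMe at 80 °C would then give two diastereomeric dienes, methyl (5R,6R)-5-{[(2S)-2-methoxy-2-phenylacetyl]oxy}-6-[(triisopropylsilyl)oxy]cyclohexa-1,3-diene-1-carboxylate F3 and methyl (5S,6S)-5-{[(2S)-2-methoxy-2-phenylacetyl]oxy}-6-[(triisopropylsilyl)oxy]cyclohexa-1,3-diene-1-carboxylate F4, to be separated by chromatography or crystallisation. Reduction of F3 with i-Bu2AlH removes the chiral acyl group together with the methyl ester and gives 12.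

Step 4. Protodeboronation or hydrolysis of the β-silyloxy alkenylboronate, and slow boron-to-copper transfer from the pinacol ester, may outrun C–O bond formation; divalent copper may also degrade the silyl enol ether oxidatively. The fallback oxidises the C–B bond instead of coupling it. It sets out from 6 and comes back at 8. Anhydrous Me3NO in THF should convert 6 with retention of geometry into the enol borate 4,4,5,5-tetramethyl-2-({(E)-2-[(triisopropylsilyl)oxy]ethenyl}oxy)-1,3,2-dioxaborolane F5. t-BuOK should then release potassium (E)-2-[(triisopropylsilyl)oxy]ethenolate F6, which is O-benzoylated with benzoic anhydride at −78 °C to give 8.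

Step 2. Methoxide may also attack the oxygen-bound silicon, because the ynolate is a good leaving group, and so destroy the ynol ether; the volatile product may in addition be lost on concentration. The fallback reverses the order of C-desilylation and O-silylation, so that no selectivity between two silyl groups is needed. It sets out from ynolate 3 and comes back at 5. Protonation of 3 on carbon (HCl in Et2O, −78 °C) should give (trimethylsilyl)ketene F7, isolable by distillation. t-BuOK in THF should cleave its C–Si bond to potassium ethynolate F8, and TIPSOTf should silylate this on oxygen to give 5.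

**Further compounds**
F1 | step 5 | (E)-2-[(triisopropylsilyl)oxy]ethenyl (2S)-2-methoxy-2-phenylacetate | CO[C@H](C(=O)O/C=C/O[Si](C(C)C)(C(C)C)C(C)C)c1ccccc1
F2 | step 5 | methyl (1R,4S,7R,8R)-7-{[(2S)-2-methoxy-2-phenylacetyl]oxy}-3-oxo-8-[(triisopropylsilyl)oxy]-2-oxabicyclo[2.2.2]oct-5-ene-4-carboxylate | COC(=O)[C@@]12C=C[C@@H](OC1=O)[C@@H](OC(=O)[C@@H](OC)c3ccccc3)[C@@H]2O[Si](C(C)C)(C(C)C)C(C)C
F3 | step 5 | methyl (5R,6R)-5-{[(2S)-2-methoxy-2-phenylacetyl]oxy}-6-[(triisopropylsilyl)oxy]cyclohexa-1,3-diene-1-carboxylate | COC(=O)C1=CC=C[C@@H](OC(=O)[C@@H](OC)c2ccccc2)[C@@H]1O[Si](C(C)C)(C(C)C)C(C)C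
F4 | step 5 | methyl (5S,6S)-5-{[(2S)-2-methoxy-2-phenylacetyl]oxy}-6-[(triisopropylsilyl)oxy]cyclohexa-1,3-diene-1-carboxylate | COC(=O)C1=CC=C[C@H](OC(=O)[C@@H](OC)c2ccccc2)[C@H]1O[Si](C(C)C)(C(C)C)C(C)C
F5 | step 4 | 4,4,5,5-tetramethyl-2-({(E)-2-[(triisopropylsilyl)oxy]ethenyl}oxy)-1,3,2-dioxaborolane | CC(C)[Si](O/C=C/OB1OC(C)(C)C(C)(C)O1)(C(C)C)C(C)C
F6 | step 4 | potassium (E)-2-[(triisopropylsilyl)oxy]ethenolate | [K+].[O-]/C=C/O[Si](C(C)C)(C(C)C)C(C)C
F7 | step 2 | (trimethylsilyl)ketene | C[Si](C)(C)C=C=O
F8 | step 2 | potassium ethynolate | [K+].[O-]C#C
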